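**Retrosynthetic overview**
1. Target = 7,4'-dihydroxyisoflavone with a (1Z,3R)-3,7-dimethylocta-1,6-dienyl chain at C3'. Last moves: acetate removal, cis-semihydrogenation of an aryl alkyne, Sonogashira coupling of a 3'-iodoisoflavone with (R)-3,7-dimethyloct-6-en-1-yne.
2. The alkyne comes from (R)-citronellal by net dehydration, so the only stereocentre is taken from the chiral pool.
3. Ring C (the 4-pyranone) closes by acid cyclisation of a 2-aryl-3,3-dimethoxypropiophenone, which arises from a 2'-hydroxychalcone by oxidative 1,2-aryl shift.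
4. Key C–C bond: intermolecular Claisen–Schmidt aldol condensation of a ring A acetophenone with a ring B 3-iodobenzaldehyde.
5. Ring order: rings A and B are bought as benzene rings; ring C is the only ring formed (step 5).

Assumption: (R)-(+)-citronellal of high enantiopurity (≥97% ee grade) and 4-hydroxy-3-iodobenzaldehyde are taken as catalogue compounds.

**Route**

Step 1
Reactants: 1 1-(2,4-dihydroxyphenyl)ethanone
Product: 2 1-[4-(benzyloxy)-2-hydroxyphenyl]ethanone
Conditions: BnBr (1.05 equiv), K2CO3 (1.2 equiv), acetone, reflux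
Reagents that add atoms: benzyl bromide, BrCc1ccccc1
Why: Williamson etherification is selective for the 4-OH because the 2-OH is held in a hydrogen bond to the ketone and is much less nucleophilic.

Step 2
Reactants: 3 4-hydroxy-3-iodobenzaldehyde
Product: 4 4-(benzyloxy)-3-iodobenzaldehyde
Conditions: BnBr (1.1 equiv), K2CO3 (1.5 equiv), DMF, rt
Reagents that add atoms: benzyl bromide, BrCc1ccccc1
Why: Williamson etherification of the acidic phenol gives a benzyl ether that survives the base, oxidant and acid of steps 3 to 5 and blocks phenol oxidation in step 4.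

Step 3
Reactants: 2 1-[4-(benzyloxy)-2-hydroxyphenyl]ethanone; 4 4-(benzyloxy)-3-iodobenzaldehyde
Product: 6 (E)-1-[4-(benzyloxy)-2-hydroxyphenyl]-3-[4-(benzyloxy)-3-iodophenyl]prop-2-en-1-one, via aldol adduct 5 (not isolated)
Conditions: KOH (50% aq, 10 equiv), EtOH/THF, rt, 24–48 h; then cold dilute HCl
Reagents that add atoms: none
Why: Claisen–Schmidt crossed aldol condensation, in which the acetophenone enolate adds to the non-enolisable aldehyde and E1cB dehydration gives the conjugated (E)-chalcone, joining the ring A and ring B fragments.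

Step 4
Reactants: 6 (E)-1-[4-(benzyloxy)-2-hydroxyphenyl]-3-[4-(benzyloxy)-3-iodophenyl]prop-2-en-1-one
Product: 7 1-[4-(benzyloxy)-2-hydroxyphenyl]-2-[4-(benzyloxy)-3-iodophenyl]-3,3-dimethoxypropan-1-one (racemic)
Conditions: Tl(NO3)3·3H2O (1.2 equiv), MeOH/CH2Cl2, rt; filter off TlNO3, aqueous NaHCO3 work-up (toxic thallium salts, closed handling)
Reagents that add atoms: methanol, CO
Why: Oxidative rearrangement of a chalcone, in which methoxythallation of the enone by trivalent thallium is followed by 1,2-shift of the electron-rich para-alkoxyaryl ring with loss of TlNO3 and trapping of the oxocarbenium ion by methanol (the new stereocentre is racemic and is destroyed in step 5).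

Step 5
Reactants: 7 1-[4-(benzyloxy)-2-hydroxyphenyl]-2-[4-(benzyloxy)-3-iodophenyl]-3,3-dimethoxypropan-1-one
Product: 8 7-(benzyloxy)-3-[4-(benzyloxy)-3-iodophenyl]-4H-chromen-4-one
Conditions: 10% aq HCl, MeOH/THF, reflux, 3 h
Reagents that add atoms: none
Why: Acid-catalysed cyclocondensation, in which the 2-hydroxyl attacks the activated acetal and the 2-methoxyisoflavanone loses methanol to form ring C, while benzyl ethers and the aryl iodide are inert to dilute HCl.

Step 6
Reactants: 8 7-(benzyloxy)-3-[4-(benzyloxy)-3-iodophenyl]-4H-chromen-4-one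
Product: 9 7-hydroxy-3-(4-hydroxy-3-iodophenyl)-4H-chromen-4-one
Conditions: BCl3 (1 M in CH2Cl2, 6 equiv), pentamethylbenzene (6 equiv), CH2Cl2, −78 → 0 °C; MeOH then water
Reagents that add atoms: none
Why: Lewis-acid ether cleavage with Friedel–Crafts capture of the benzyl cation by pentamethylbenzene is a non-reductive debenzylation that keeps the C–I bond and the pyranone C2=C3 bond, which hydrogenolysis would not.

Step 7
Reactants: 9 7-hydroxy-3-(4-hydroxy-3-iodophenyl)-4H-chromen-4-one
Product: 10 3-[4-(acetyloxy)-3-iodophenyl]-4-oxo-4H-chromen-7-yl acetate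
Conditions: Ac2O (4 equiv), pyridine, DMAP (cat.), rt
Reagents that add atoms: acetic anhydride, CC(=O)OC(C)=O
Why: Nucleophile-catalysed O-acylation gives acetates that prevent benzofuran formation from the ortho-iodophenol in step 9 and later come off under mild base that the diene tolerates.

Step 8
Reactants: 11 (3R)-3,7-dimethyloct-6-enal, (R)-(+)-citronellal
Product: 13 (3R)-3,7-dimethyloct-6-en-1-yne, via enol nonaflate 12 (not isolated)
Conditions: nonafluorobutane-1-sulfonyl fluoride (NfF, 1.25 equiv), phosphazene base P2-Et (2.5 equiv), DMF, −30 °C → rt; pentane extraction, careful distillation; ee checked by chiral GC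
Reagents that add atoms: none
Why: Enol sulfonate formation and E2 elimination (aldehyde-to-alkyne dehydration with no change in carbon count) involve only C1 and C2, so the C3 stereocentre of citronellal is carried over unchanged as the (R)-propargylic centre.

Step 9
Reactants: 10 3-[4-(acetyloxy)-3-iodophenyl]-4-oxo-4H-chromen-7-yl acetate; 13 (3R)-3,7-dimethyloct-6-en-1-yne (1.3 equiv)
Product: 14 3-{4-(acetyloxy)-3-[(3R)-3,7-dimethyloct-6-en-1-yn-1-yl]phenyl}-4-oxo-4H-chromen-7-yl acetate
Conditions: Pd(PPh3)2Cl2 (3 mol%), CuI (6 mol%), Et3N (4 equiv), degassed THF, rt → 40 °C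
Reagents that add atoms: none
Why: Sonogashira coupling, in which the aryl iodide adds oxidatively to zerovalent palladium formed in situ and the copper acetylide transmetalates at near room temperature, leaves the aryl acetates, the chromone and the propargylic stereocentre intact.

Step 10
Reactants: 14 3-{4-(acetyloxy)-3-[(3R)-3,7-dimethyloct-6-en-1-yn-1-yl]phenyl}-4-oxo-4H-chromen-7-yl acetate
Product: 15 3-{4-(acetyloxy)-3-[(1Z,3R)-3,7-dimethylocta-1,6-dien-1-yl]phenyl}-4-oxo-4H-chromen-7-yl acetate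
Conditions: H2 (1 atm), Pd/CaCO3 poisoned with Pb(OAc)2 (5 wt% Pd), quinoline (0.3 equiv), EtOAc, rt; stop at one equivalent of H2 (HPLC/NMR control)
Reagents that add atoms: none
Why: Lindlar semihydrogenation delivers one equivalent of H2 syn on the poisoned palladium surface to give the (Z)-styrene, while the trisubstituted alkene, the chromone C2=C3 bond and the allylic stereocentre are not touched.

Step 11
Reactants: 15 3-{4-(acetyloxy)-3-[(1Z,3R)-3,7-dimethylocta-1,6-dien-1-yl]phenyl}-4-oxo-4H-chromen-7-yl acetate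
Product: 16 3-{3-[(1Z,3R)-3,7-dimethylocta-1,6-dien-1-yl]-4-hydroxyphenyl}-7-hydroxy-4H-chromen-4-one (CNP0200226.1)
Conditions: K2CO3 (0.5 equiv), MeOH/THF, 0 °C → rt, 1 h; aq NH4Cl; exclude light
Reagents that add atoms: none
Why: Base-catalysed transesterification of the two aryl acetates uses no acid, so Z-to-E isomerisation of the ortho-hydroxystyrene and hydration or cyclisation of the trisubstituted alkene are avoided.

**Compound list**
1 | 1-(2,4-dihydroxyphenyl)ethanone | CC(=O)c1ccc(O)cc1O | starting material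
2 | 1-[4-(benzyloxy)-2-hydroxyphenyl]ethanone | CC(=O)c1ccc(OCc2ccccc2)cc1O | intermediate
3 | 4-hydroxy-3-iodobenzaldehyde | Ic1cc(C=O)ccc1O | starting material
4 | 4-(benzyloxy)-3-iodobenzaldehyde | Ic1cc(C=O)ccc1OCc1ccccc1 | intermediate
5 | 1-[4-(benzyloxy)-2-hydroxyphenyl]-3-[4-(benzyloxy)-3-iodophenyl]-3-hydroxypropan-1-one (racemic aldol adduct) | Ic1cc(C(O)CC(=O)c2ccc(OCc3ccccc3)cc2O)ccc1OCc1ccccc1 | intermediate (not isolated)
6 | (E)-1-[4-(benzyloxy)-2-hydroxyphenyl]-3-[4-(benzyloxy)-3-iodophenyl]prop-2-en-1-one | Ic1cc(/C=C/C(=O)c2ccc(OCc3ccccc3)cc2O)ccc1OCc1ccccc1 | intermediate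
7 | 1-[4-(benzyloxy)-2-hydroxyphenyl]-2-[4-(benzyloxy)-3-iodophenyl]-3,3-dimethoxypropan-1-one (racemic) | Ic1cc(C(C(OC)OC)C(=O)c2ccc(OCc3ccccc3)cc2O)ccc1OCc1ccccc1 | intermediate
8 | 7-(benzyloxy)-3-[4-(benzyloxy)-3-iodophenyl]-4H-chromen-4-one | Ic1cc(-c2coc3cc(OCc4ccccc4)ccc3c2=O)ccc1OCc1ccccc1 | intermediate
9 | 7-hydroxy-3-(4-hydroxy-3-iodophenyl)-4H-chromen-4-one | Ic1cc(-c2coc3cc(O)ccc3c2=O)ccc1O | intermediate
10 | 3-[4-(acetyloxy)-3-iodophenyl]-4-oxo-4H-chromen-7-yl acetate | Ic1cc(-c2coc3cc(OC(C)=O)ccc3c2=O)ccc1OC(C)=O | intermediate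
11 | (3R)-3,7-dimethyloct-6-enal, (R)-(+)-citronellal | CC(C)=CCC[C@@H](C)CC=O | starting material
12 | (3R)-3,7-dimethylocta-1,6-dien-1-yl nonafluorobutane-1-sulfonate (E/Z mixture) | CC(C)=CCC[C@@H](C)C=COS(=O)(=O)C(F)(F)C(F)(F)C(F)(F)C(F)(F)F | intermediate (not isolated)
13 | (3R)-3,7-dimethyloct-6-en-1-yne | CC(C)=CCC[C@@H](C)C#C | intermediate
14 | 3-{4-(acetyloxy)-3-[(3R)-3,7-dimethyloct-6-en-1-yn-1-yl]phenyl}-4-oxo-4H-chromen-7-yl acetate | CC(C)=CCC[C@@H](C)C#Cc1cc(-c2coc3cc(OC(C)=O)ccc3c2=O)ccc1OC(C)=O | intermediate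
15 | 3-{4-(acetyloxy)-3-[(1Z,3R)-3,7-dimethylocta-1,6-dien-1-yl]phenyl}-4-oxo-4H-chromen-7-yl acetate | CC(C)=CCC[C@@H](C)/C=C\c1cc(-c2coc3cc(OC(C)=O)ccc3c2=O)ccc1OC(C)=O | intermediate
16 | 3-{3-[(1Z,3R)-3,7-dimethylocta-1,6-dien-1-yl]-4-hydroxyphenyl}-7-hydroxy-4H-chromen-4-one | CC(C)=CCC[C@@H](C)/C=C\c1cc(-c2coc3cc(O)ccc3c2=O)ccc1O | target

**Totals**
Total step count: 11.
Longest linear sequence: 9 steps (1 or 2, then 3, 4, 5, 6, 7, 9, 10, 11).

**Three steps most likely to fail, with fallbacks**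

Step 4 (oxidative aryl shift with Tl(NO3)3; aurone or flavone by-products from the free 2'-hydroxyl, toxic reagent). The fallback replaces the oxidative aryl shift by a chalcone epoxide rearrangement. It sets out from 6 and comes back at 8. The 2'-hydroxyl of 6 is capped with MOMCl and NaH in DMF at 0 °C to give (E)-1-[4-(benzyloxy)-2-(methoxymethoxy)phenyl]-3-[4-(benzyloxy)-3-iodophenyl]prop-2-en-1-one F1. Weitz–Scheffer epoxidation (30% H2O2, NaOH, MeOH/THF, 0 °C) gives the racemic trans epoxide [4-(benzyloxy)-2-(methoxymethoxy)phenyl]{3-[4-(benzyloxy)-3-iodophenyl]oxiran-2-yl}methanone F2. BF3·OEt2 in CH2Cl2 at 0 °C opens the epoxide at the benzylic carbon and the aroyl group migrates, giving 2-[4-(benzyloxy)-3-iodophenyl]-3-[4-(benzyloxy)-2-(methoxymethoxy)phenyl]-3-oxopropanal F3. Refluxing F3 with 10% HCl in MeOH removes the methoxymethyl group and the freed phenol condenses with the formyl group to give 8.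

Step 8 (one-pot nonaflation and elimination; aldol self-condensation of the aldehyde, volatile product). The fallback goes through a hydrazone and a vinyl iodide instead of an enol sulfonate. It sets out from 11 and comes back at 13. Condensation of 11 with excess hydrazine hydrate in EtOH at 0 °C → rt gives (3R)-3,7-dimethyloct-6-enal hydrazone F4. Barton vinyl iodide synthesis (I2, 1,1,3,3-tetramethylguanidine, Et2O, 0 °C) gives (3R)-1-iodo-3,7-dimethylocta-1,6-diene F5 as an E/Z mixture. Dehydroiodination with LDA (2.2 equiv, THF, −78 → 0 °C) gives the lithium acetylide, which is protected against propargylic isomerisation, and on quenching gives 13.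

Step 10 (semihydrogenation; over-reduction or partial Z-to-E isomerisation). The fallback builds the Z-alkene before the aryl–alkenyl bond and so avoids both the alkyne coupling and the hydrogenation. It sets out from 13 and 10 and comes back at 15. Alkyne 13 is deprotonated with n-BuLi in THF at −78 °C, borylated with 2-isopropoxy-4,4,5,5-tetramethyl-1,3,2-dioxaborolane and treated with HCl in Et2O, giving 2-[(3R)-3,7-dimethyloct-6-en-1-yn-1-yl]-4,4,5,5-tetramethyl-1,3,2-dioxaborolane F6. Hydrozirconation with Cp2Zr(H)Cl in THF at rt followed by water gives the cis alkenylboronate 2-[(1Z,3R)-3,7-dimethylocta-1,6-dien-1-yl]-4,4,5,5-tetramethyl-1,3,2-dioxaborolane F7. Suzuki–Miyaura coupling of F7 with iodide 10 (Pd(PPh3)4 5 mol%, CsF 3 equiv, THF, 60 °C) proceeds with retention of the Z geometry and gives 15.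

**Further compounds**
F1 | step 4 | (E)-1-[4-(benzyloxy)-2-(methoxymethoxy)phenyl]-3-[4-(benzyloxy)-3-iodophenyl]prop-2-en-1-one | Ic1cc(/C=C/C(=O)c2ccc(OCc3ccccc3)cc2OCOC)ccc1OCc1ccccc1
F2 | step 4 | [4-(benzyloxy)-2-(methoxymethoxy)phenyl]{3-[4-(benzyloxy)-3-iodophenyl]oxiran-2-yl}methanone (racemic trans, one enantiomer drawn) | Ic1cc([C@H]2O[C@@H]2C(=O)c2ccc(OCc3ccccc3)cc2OCOC)ccc1OCc1ccccc1
F3 | step 4 | 2-[4-(benzyloxy)-3-iodophenyl]-3-[4-(benzyloxy)-2-(methoxymethoxy)phenyl]-3-oxopropanal (racemic) | Ic1cc(C(C=O)C(=O)c2ccc(OCc3ccccc3)cc2OCOC)ccc1OCc1ccccc1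
F4 | step 8 | (3R)-3,7-dimethyloct-6-enal hydrazone | CC(C)=CCC[C@@H](C)CC=NN
F5 | step 8 | (3R)-1-iodo-3,7-dimethylocta-1,6-diene (E/Z mixture) | CC(C)=CCC[C@@H](C)C=CI
F6 | step 10 | 2-[(3R)-3,7-dimethyloct-6-en-1-yn-1-yl]-4,4,5,5-tetramethyl-1,3,2-dioxaborolane | CC(C)=CCC[C@@H](C)C#CB1OC(C)(C)C(C)(C)O1
F7 | step 10 | 2-[(1Z,3R)-3,7-dimethylocta-1,6-dien-1-yl]-4,4,5,5-tetramethyl-1,3,2-dioxaborolane | CC(C)=CCC[C@@H](C)/C=C\B1OC(C)(C)C(C)(C)O1
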